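Compound numbers used throughout: 5 is the coumarin aldehyde, 9 the aldol, 11 its propanoate, 13 the enol triflate, 16 the ring-D lactone, 19 the dithiane, 21 the hydroxy ketone, 23 the diketone lactol and 24 the target. Atom numbers (C1 to C30) follow the heavy-atom order of the target SMILES.

## Analysis of the target

The target is pentacyclic: a 5-methylcoumarin (rings A and B) is fused through C10–C11 to a 1,3-dioxin (ring C: C10, C11, O13, C14, O21, C22), which shares C14–O21–C22 with an oxane (ring D: C14, O21, C22, C23, C24, C29), so rings C and D form a 2,9-dioxabicyclo[3.3.1]nonane; ring D is fused at C23–C24 to a cyclopentene (ring E) with the alkene at C24=C25. There are five stereocentres: C27, C23 and C22 are contiguous (methyl C28 trans to C22 on ring E, H22 and H23 anti), C14 is a ketal bridgehead whose configuration is tied geometrically to C22 (O13 and C10 must be cis on ring D), and C29 carries a methyl group between the alkene carbon C24 and the ketal carbon C14. Because C10 has to be axial on ring D while ring E holds C27 in the plane of C24=C25, ring D of the target cannot be a chair; it is a boat with O21 and C24 at prow and stern, in which the C29 methyl lies beside O13 and away from the C15 acyl group. The sensitive features are the α-keto ketal at C14/C15, the vinylogous carbonate of the coumarin (electrophilic at C11 and C8), the skipped alkene C24=C25, which can slip to C24=C29 whenever C14 is a carbonyl, and the β-oxygenated carbonyl relationship C22–C23–C24 at the ketone stage (retro-aldol cleavage, elimination). The difficulty is regio- and stereocontrol around C24: a trisubstituted alkene exactly at C24=C25, C29 attached to it, and an acyl-bearing quaternary ketal carbon C14 built without disturbing C29 or C22. The strategy rests on one feature: C29 is both the α-carbon of the carboxyl-level carbon C14 and a substituent on the alkene carbon C24, and C14 is joined to C22 through O21, so ring D is a δ-lactone in disguise that can be closed between C24 and C29.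

## Retrosynthetic reasoning

**Ring C (bond from C11 to the ketal oxygen).** Cutting the C11–O bond of 24, with the oxygen staying on C14, gives the hemiketal 23, in which the coumarin still carries its O-methyl group. This is the right place to cut because the bicyclic ketal is the thermodynamic resting form: C14 can only bridge with its oxygen cis to the coumarin on C22, so its configuration needs no separate control, and the boat-shaped ring D of 24 favours the (29R) methyl. The forward reaction is an acid-catalysed alkoxy exchange at the vinylogous ester carbon C11.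

**C15 carbonyl and the C14–C15 bond.** The hemiketal 23 is the closed form of the δ-hydroxy 1,2-diketone 22, which comes from the 2-acyl dithiane 21. Cutting C14–C15 in 21 gives the lactone 16 and the lithiated form 20 of dithiane 19. The lactone holds C14 at the carboxyl level, so a single acyl anion addition delivers the 1,2-dicarbonyl without any redox adjustment. The forward reaction must add once to C14 and must not attack the coumarin.

**Ring D (C24–C29), the key disconnection.** Cutting C24–C29 in 16 gives the propanoate ester 13, which has the enolisable carbon C29 and the enol triflate carbon C24 in a 1,6 relationship. A cut here fixes the alkene position through the triflate, which a dehydration or a Wittig-type route to C24=C25 could not guarantee. The forward reaction is an intramolecular palladium-catalysed alkenylation of the zinc enolate 15.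

**Functional group adjustment.** The enol triflate 13 comes from ketone 11 by kinetic enolisation at C25, and 11 from the aldol 9 by O-acylation with 10. Acylating before the triflation blocks retro-aldol cleavage and brings in C14, C29 and C30.

**C22–C23 and C27–C28.** Cutting both bonds in 9 gives aldehyde 5, enone 6 and the methyl donor 7. One tandem conjugate addition–aldol reaction sets C27 (catalyst control), C23 (trans to the new methyl) and C22 (anti aldol through the cyclic enolate 8).

**Small building blocks.** Aldehyde 5 goes back through the chloro aldehyde 4 and the 4-hydroxycoumarin 3 to ketone 1 and carbonate 2. Dithiane 19 comes from aldehyde 17 and dithiol 18.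

## Alternatives that were turned down

**Alternative 1:** allenylsilane [3+2] annulation for ring E.
- Disconnection: C26–C27 and C23–C24.
- Forward key step: the enone 3-[(2E)-but-2-enoyl]-4-methoxy-5-methylcoumarin A1 and the allenylsilane A2, which already carries the C29 propanoate arm, undergo a Danheiser annulation under a chiral Sc(OTf)3–pybox Lewis acid to give the silylated cyclopentene A3.
- For it: it is convergent, forms two C–C bonds and ring E in one step with C23/C27 trans, and the C24–C29 bond arrives ready-made.
- Against it for this target: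
  - C22 emerges as a ketone, so a diastereoselective reduction is needed next to C23, which is epimerisable in this vinylogous tricarbonyl system.
  - The silyl group on C25 has to be removed under acid without moving the alkene.
  - The C29 centre of A2 sits between an allene and an ester and is configurationally fragile; it must also match the catalyst.
  - The annulation normally needs a stoichiometric strong Lewis acid, and a catalytic enantioselective version on a β-methyl enone with a chelating 4-methoxycoumarin is unproven.
- Comparison: it is stronger on convergence and bond count (two bonds and two stereocentres against one bond). The chosen strategy offers in its place C22 at the alcohol level from the start, an alkene position fixed by the triflate, and stereocentres set by reactions of established sense.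

**Alternative 2:** three-component methyl addition and aldol as the strategic step.
- Disconnection: C27–C28 and C22–C23.
- Forward key step: 7 adds to 6 under Cu(OTf)2 and a chiral phosphoramidite, and the zinc enolate is trapped by 5 to give the aldol A4, which is identical with 9.
- For it: three stereocentres and two bonds in one operation from commercial inputs.
- Against it: it closes no ring and does not say how the ketone carbon C24 becomes the alkene carbon bonded to C29, nor how C14 is built. A plan that adds a three-carbon nucleophile to the C24 ketone and dehydrates would face three possible alkene positions and the retro-aldol lability of A4.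
- Comparison: on the opening it is equal, because the chosen route uses this very reaction as step 4. The chosen strategy adds the answer for ring D, C29 and the alkene.

**Alternative 3:** coumarin built last on a preformed pyran.
- Disconnection: C10–C11, O7–C8 and O13–C14.
- Forward key step: the lithium enolate at C10 of the ring-D methyl ketal A5, which carries an acetic ester arm on C22 and the dithiane on C15, is acylated by 2,2,5-trimethyl-4H-1,3-benzodioxin-4-one A6; the freed phenoxide lactonises to ring B, and acid exchanges the methyl ketal for O13 to give the bridged ketal A7.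
- For it: the electrophilic 4-alkoxycoumarin never meets an enolate, palladium or a dithiane anion. On this point it is stronger than the chosen route, whose main chemoselectivity risks (steps 7 and 9) come from C11 and C8.
- Against it:
  - The C10 enolate of A5 has O21 on its β-carbon C22, so β-elimination that opens ring D competes directly with acylation.
  - A5 needs ring D, C29, the C14 ketal and the dithiane assembled without the coumarin, which is a longer sequence with a less direct way to set C22.
  - The final exchange must take place at a ketal carbon next to a quaternary dithiane carbon.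
- Comparison: it handles the heterocycle more safely but is longer and has the elimination flaw. The chosen strategy offers a shorter route and no β-alkoxy enolate.

Key step: step 7

Assumption: the (S,R,R) phosphoramidite is taken to deliver the methyl group of 7 to the face of 6 that gives (3S)-8, by analogy with its sense on six-membered enones; if the sense is opposite, the enantiomeric ligand is used and nothing else changes.

Remark: 21 and 23 are drawn in the tautomeric form expected to dominate (open hydroxy ketone and hemiketal); 23 is drawn as the anomer that can close, and its anomers interconvert through 22.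

## Route

Step 1
Reactants: 1 1-(2-hydroxy-6-methylphenyl)ethanone; 2 diethyl carbonate
Product: 3 4-hydroxy-5-methyl-2H-chromen-2-one
Conditions: NaH (3 equiv), 2 (5 equiv), PhMe, 100 °C; then 1 M HCl
Reagents that add atoms: none
Why: Claisen-type C-acylation of the acetophenone enolate by the carbonate, then lactonisation of the β-keto ester onto the phenoxide; this is the standard conversion of 2-hydroxyacetophenones into 4-hydroxycoumarins, and the ortho methyl group C1 is a spectator.

Step 2
Reactants: 3 4-hydroxy-5-methyl-2H-chromen-2-one
Product: 4 4-chloro-5-methyl-2-oxo-2H-chromene-3-carbaldehyde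
Conditions: POCl3 (3 equiv), DMF, 0 → 60 °C; then ice, aq. NaOAc
Reagents that add atoms: N,N-dimethylformamide (CN(C)C=O); phosphoryl chloride (O=P(Cl)(Cl)Cl); water (O)
Why: Vilsmeier–Haack reaction: the chloroiminium salt formylates the nucleophilic C10 and the vinylogous acid hydroxyl on C11 is exchanged for chloride, the established route from 4-hydroxycoumarins to 4-chloro-3-formylcoumarins; aqueous work-up frees the aldehyde.

Step 3
Reactants: 4 4-chloro-5-methyl-2-oxo-2H-chromene-3-carbaldehyde
Product: 5 4-methoxy-5-methyl-2-oxo-2H-chromene-3-carbaldehyde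
Conditions: NaOMe (1.05 equiv), MeOH/THF, −10 → 0 °C
Reagents that add atoms: sodium methoxide (C[O-].[Na+])
Why: Addition–elimination at C11, which is activated by both the formyl group and the lactone carbonyl, so one equivalent of methoxide at low temperature should displace chloride before it opens the lactone; the methoxy group masks the vinylogous acid and is the leaving group of step 11.

Step 4
Reactants: 6 cyclopent-2-en-1-one; 7 dimethylzinc; 5 4-methoxy-5-methyl-2-oxo-2H-chromene-3-carbaldehyde
Product: 9 (2S,3S)-2-[(R)-hydroxy(4-methoxy-5-methyl-2-oxo-2H-chromen-3-yl)methyl]-3-methylcyclopentan-1-one, via methylzinc (3S)-3-methylcyclopent-1-en-1-olate 8 (not isolated)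
Conditions: Cu(OTf)2 (2 mol %), (S,R,R)-binaphthol bis(1-phenylethyl)amine phosphoramidite (4 mol %), 7 (1.3 equiv), PhMe, −30 °C; then 5 in CH2Cl2, −30 °C; aq. NH4Cl
Reagents that add atoms: none
Why: Tandem copper-catalysed conjugate addition–aldol reaction: the ligand sets C27 (S), the regiodefined zinc enolate 8 adds to the aldehyde anti to the new methyl group (trans C23/C27), and the closed Zimmerman–Traxler transition state of the (E)-configured cyclic enolate leads to the anti aldol, which is (22R). The minor syn aldol would be removed by chromatography and the enantiomeric purity of 9 raised by recrystallisation if needed.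

Step 5
Reactants: 9 (2S,3S)-2-[(R)-hydroxy(4-methoxy-5-methyl-2-oxo-2H-chromen-3-yl)methyl]-3-methylcyclopentan-1-one; 10 propanoyl chloride
Product: 11 (R)-(4-methoxy-5-methyl-2-oxo-2H-chromen-3-yl)[(1S,2S)-2-methyl-5-oxocyclopentyl]methyl propanoate
Conditions: 10 (1.5 equiv), pyridine (3 equiv), DMAP (0.1 equiv), CH2Cl2, 0 °C
Reagents that add atoms: none
Why: DMAP-catalysed O-acylation of the secondary alcohol with retention at C22; weakly basic conditions at 0 °C avoid retro-aldol cleavage and elimination across C22–C23, and the ester installs C14, C29 and C30.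

Step 6
Reactants: 11 (R)-(4-methoxy-5-methyl-2-oxo-2H-chromen-3-yl)[(1S,2S)-2-methyl-5-oxocyclopentyl]methyl propanoate
Product: 13 (R)-(4-methoxy-5-methyl-2-oxo-2H-chromen-3-yl)[(1S,5S)-5-methyl-2-{[(trifluoromethyl)sulfonyl]oxy}cyclopent-2-en-1-yl]methyl propanoate, via potassium cyclopentenolate 12 (not isolated)
Conditions: KN(SiMe3)2 (1.1 equiv), THF, −78 °C (11 added to the base); PhNTf2 (1.2 equiv), −78 → −40 °C
Reagents that add atoms: N-phenylbis(trifluoromethanesulfonimide) (O=S(=O)(N(c1ccccc1)S(=O)(=O)C(F)(F)F)C(F)(F)F)
Why: Kinetic deprotonation by a hindered amide base occurs at the unhindered C25 methylene rather than at the tertiary C23 (whose enolate would expel propanoate) or at the less acidic ester α-carbon, and O-triflation of enolate 12 fixes the alkene as C24=C25; standard regioselective enol triflate formation from a 2-substituted cyclopentanone.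

Step 7
Reactants: 13 (R)-(4-methoxy-5-methyl-2-oxo-2H-chromen-3-yl)[(1S,5S)-5-methyl-2-{[(trifluoromethyl)sulfonyl]oxy}cyclopent-2-en-1-yl]methyl propanoate
Product: 16 (1R,4R,7S,7aR)-1-(4-methoxy-5-methyl-2-oxo-2H-chromen-3-yl)-4,7-dimethyl-4,6,7,7a-tetrahydrocyclopenta[c]pyran-3(1H)-one, via lithium ester enolate 14 (not isolated), via chlorozinc ester enolate 15 (not isolated)
Conditions: LiN(SiMe3)2 (1.15 equiv), THF, −78 °C; ZnCl2 (1.3 equiv), −78 → 0 °C; Pd2(dba)3 (5 mol %), P(t-Bu)3 (12 mol %), 23 → 45 °C; aq. NH4Cl
Reagents that add atoms: none
Why: LiN(SiMe3)2 removes a C29 hydrogen of the propanoate (the only carbonyl α-hydrogens left once C24 is an enol triflate), and ZnCl2 turns the lithium enolate 14 into the milder Reformatsky-type enolate 15. Zerovalent palladium carrying P(t-Bu)3 inserts into the C24–O bond of the triflate, 15 transmetallates to a C-bound palladium enolate inside a seven-membered palladacycle, and reductive elimination forms C24–C29. The closest known reaction type is the palladium-catalysed α-alkenylation and α-arylation of zinc ester enolates, including intramolecular variants with alkenyl halides and triflates. Ring D closes as a six-membered lactone in a formal 6-(enolendo)-exo-trig sense, which is accessible because the enolate has lost the strong s-trans preference of the parent ester about C14–O21. The alkene cannot be misplaced: the triflate defines it as C24=C25, and α-protonation on work-up of any zinc dienolate formed from the product returns the β,γ-unsaturated lactone. The step needs C-alkenylation to outrun addition of the enolate to the vinylogous ester carbon C11; the zinc counter-ion, the peri methyl group C1 and the fully substituted C10 all disfavour that addition. C29 is set under substrate control in the palladacycle, but the cyclopentene fusion forces ring D into the one half-chair in which the (29R) methyl is pseudo-axial, so only a modest bias is expected; the centre is not relied on here, because it stays epimerisable until step 11, where ring closure selects the (29R) series.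

Step 8
Reactants: 17 3-methylbutanal; 18 propane-1,3-dithiol
Product: 19 2-(2-methylpropyl)-1,3-dithiane
Conditions: BF3·OEt2 (0.2 equiv), CH2Cl2, 0 → 23 °C
Reagents that add atoms: none
Why: Lewis acid-catalysed dithioacetalisation of an aldehyde, the standard entry to a Corey–Seebach acyl anion equivalent.

Step 9
Reactants: 19 2-(2-methylpropyl)-1,3-dithiane; 16 (1R,4R,7S,7aR)-1-(4-methoxy-5-methyl-2-oxo-2H-chromen-3-yl)-4,7-dimethyl-4,6,7,7a-tetrahydrocyclopenta[c]pyran-3(1H)-one
Product: 21 (2R)-2-{(4S,5R)-5-[(R)-hydroxy(4-methoxy-5-methyl-2-oxo-2H-chromen-3-yl)methyl]-4-methylcyclopent-1-en-1-yl}-1-[2-(2-methylpropyl)-1,3-dithian-2-yl]propan-1-one, via 2-lithio-2-(2-methylpropyl)-1,3-dithiane 20 (not isolated)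
Conditions: 19 (1.5 equiv), n-BuLi (1.4 equiv), THF, −30 °C; then 16, −78 → −40 °C; aq. NH4Cl
Reagents that add atoms: none
Why: Corey–Seebach acylation: 20 adds once to the lactone carbonyl C14, and neither the tetrahedral intermediate nor the hindered 2-acyl dithiane can take a second equivalent; the δ-lactone is expected to be more electrophilic than the coumarin carbonyl C8, which is a vinylogous carbonate, and C11 is shielded by the peri methyl group and by C22. C29 becomes α to a ketone in 21 and may epimerise, which is tolerated because the centre is settled in step 11.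

Step 10
Reactants: 21 (2R)-2-{(4S,5R)-5-[(R)-hydroxy(4-methoxy-5-methyl-2-oxo-2H-chromen-3-yl)methyl]-4-methylcyclopent-1-en-1-yl}-1-[2-(2-methylpropyl)-1,3-dithian-2-yl]propan-1-one
Product: 23 1-[(1R,3R,4R,7S,7aR)-3-hydroxy-1-(4-methoxy-5-methyl-2-oxo-2H-chromen-3-yl)-4,7-dimethyl-1,3,4,6,7,7a-hexahydrocyclopenta[c]pyran-3-yl]-3-methylbutan-1-one, via ring-opened 3,4-dione 22 (not isolated)
Conditions: PhI(OCOCF3)2 (1.5 equiv), MeCN/H2O 9:1, 0 °C
Reagents that add atoms: water (O)
Why: Oxidative hydrolysis of the dithiane by a hypervalent iodine reagent, which spares the trisubstituted alkene and the free alcohol; the freed 1,2-diketone 22 is strongly electrophilic at C14 and is expected to close to the six-membered hemiketal 23, the usual resting form of δ-hydroxy α-diketones. The anomeric centre C14 equilibrates through 22 and is not fixed here.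

Step 11
Reactants: 23 1-[(1R,3R,4R,7S,7aR)-3-hydroxy-1-(4-methoxy-5-methyl-2-oxo-2H-chromen-3-yl)-4,7-dimethyl-1,3,4,6,7,7a-hexahydrocyclopenta[c]pyran-3-yl]-3-methylbutan-1-one
Product: 24 CNP0310889.1, the bridged ketal with C14 bonded to O13, O21, C15 and C29, configured (14S,22R,23R,27S,29R) in heavy-atom numbering
Conditions: (+)-camphor-10-sulfonic acid (0.2 equiv), PhMe, 5 Å molecular sieves, 60 °C
Reagents that add atoms: none
Why: Acid-catalysed alkoxy exchange at a vinylogous ester: the C14 hydroxyl adds to C11 of the protonated 4-methoxycoumarin (6-endo-trig) and methanol is lost, closing ring C; the α-keto group disfavours ionisation at C14, so the hemiketal acts as the nucleophile and does not lose water. Only the anomer with the hydroxyl cis to the coumarin on C22 can bridge, so C14 (S) is dictated by C22. C29 can epimerise through the enol of 22, and closure should favour the (29R) lactol because in the boat-shaped ring D of the product its methyl group lies beside O13, whereas the epimer would eclipse the C15 acyl group.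

## Compound list

1 | 1-(2-hydroxy-6-methylphenyl)ethanone | CC(=O)c1c(C)cccc1O | starting material
2 | diethyl carbonate | CCOC(=O)OCC | starting material
3 | 4-hydroxy-5-methyl-2H-chromen-2-one | Cc1cccc2oc(=O)cc(O)c12 | intermediate
4 | 4-chloro-5-methyl-2-oxo-2H-chromene-3-carbaldehyde | Cc1cccc2oc(=O)c(C=O)c(Cl)c12 | intermediate
5 | 4-methoxy-5-methyl-2-oxo-2H-chromene-3-carbaldehyde | Cc1cccc2oc(=O)c(C=O)c(OC)c12 | intermediate
6 | cyclopent-2-en-1-one | O=C1C=CCC1 | starting material
7 | dimethylzinc | C[Zn]C | starting material
8 | methylzinc (3S)-3-methylcyclopent-1-en-1-olate | C[Zn]OC1=C[C@@H](C)CC1 | intermediate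
9 | (2S,3S)-2-[(R)-hydroxy(4-methoxy-5-methyl-2-oxo-2H-chromen-3-yl)methyl]-3-methylcyclopentan-1-one | Cc1cccc2oc(=O)c(c(OC)c12)[C@H](O)[C@H]1C(=O)CC[C@@H]1C | intermediate
10 | propanoyl chloride | CCC(=O)Cl | starting material
11 | (R)-(4-methoxy-5-methyl-2-oxo-2H-chromen-3-yl)[(1S,2S)-2-methyl-5-oxocyclopentyl]methyl propanoate | Cc1cccc2oc(=O)c(c(OC)c12)[C@H](OC(=O)CC)[C@H]1C(=O)CC[C@@H]1C | intermediate
12 | potassium C24=C25 enolate of 11 (potassium cyclopentenolate) | Cc1cccc2oc(=O)c(c(OC)c12)[C@H](OC(=O)CC)[C@H]1C(O[K])=CC[C@@H]1C | intermediate
13 | (R)-(4-methoxy-5-methyl-2-oxo-2H-chromen-3-yl)[(1S,5S)-5-methyl-2-{[(trifluoromethyl)sulfonyl]oxy}cyclopent-2-en-1-yl]methyl propanoate | Cc1cccc2oc(=O)c(c(OC)c12)[C@H](OC(=O)CC)[C@H]1C(OS(=O)(=O)C(F)(F)F)=CC[C@@H]1C | intermediate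
14 | lithium enolate of the propanoate of 13 (O-bound, enolate geometry not fixed) | Cc1cccc2oc(=O)c(c(OC)c12)[C@H](OC(O[Li])=CC)[C@H]1C(OS(=O)(=O)C(F)(F)F)=CC[C@@H]1C | intermediate
15 | chlorozinc enolate of the propanoate of 13 (drawn O-bound, enolate geometry not fixed) | Cc1cccc2oc(=O)c(c(OC)c12)[C@H](OC(O[Zn]Cl)=CC)[C@H]1C(OS(=O)(=O)C(F)(F)F)=CC[C@@H]1C | intermediate
16 | (1R,4R,7S,7aR)-1-(4-methoxy-5-methyl-2-oxo-2H-chromen-3-yl)-4,7-dimethyl-4,6,7,7a-tetrahydrocyclopenta[c]pyran-3(1H)-one | O=C1O[C@@H](c3c(OC)c4c(C)cccc4oc3=O)[C@H]2C(=CC[C@@H]2C)[C@H]1C | intermediate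
17 | 3-methylbutanal | CC(C)CC=O | starting material
18 | propane-1,3-dithiol | SCCCS | starting material
19 | 2-(2-methylpropyl)-1,3-dithiane | CC(C)CC1SCCCS1 | intermediate
20 | 2-lithio-2-(2-methylpropyl)-1,3-dithiane | [Li]C1(CC(C)C)SCCCS1 | intermediate
21 | (2R)-2-{(4S,5R)-5-[(R)-hydroxy(4-methoxy-5-methyl-2-oxo-2H-chromen-3-yl)methyl]-4-methylcyclopent-1-en-1-yl}-1-[2-(2-methylpropyl)-1,3-dithian-2-yl]propan-1-one | Cc1cccc2oc(=O)c(c(OC)c12)[C@H](O)[C@H]3C(=CC[C@@H]3C)[C@@H](C)C(=O)C4(CC(C)C)SCCCS4 | intermediate
22 | (2R)-2-{(4S,5R)-5-[(R)-hydroxy(4-methoxy-5-methyl-2-oxo-2H-chromen-3-yl)methyl]-4-methylcyclopent-1-en-1-yl}-6-methylheptane-3,4-dione | Cc1cccc2oc(=O)c(c(OC)c12)[C@H](O)[C@H]3C(=CC[C@@H]3C)[C@@H](C)C(=O)C(=O)CC(C)C | intermediate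
23 | 1-[(1R,3R,4R,7S,7aR)-3-hydroxy-1-(4-methoxy-5-methyl-2-oxo-2H-chromen-3-yl)-4,7-dimethyl-1,3,4,6,7,7a-hexahydrocyclopenta[c]pyran-3-yl]-3-methylbutan-1-one | O[C@@]1(C(=O)CC(C)C)O[C@@H](c3c(OC)c4c(C)cccc4oc3=O)[C@H]2C(=CC[C@@H]2C)[C@H]1C | intermediate
24 | CNP0310889.1, bridged ketal (14S,22R,23R,27S,29R) | Cc1cccc2oc(=O)c3c(c12)O[C@@]1(C(=O)CC(C)C)O[C@@H]3[C@H]2C(=CC[C@@H]2C)[C@H]1C | target

## Step count and least certain steps

Total step count: 11. Longest linear sequence: 10 steps (1 → 3 → 4 → 5 → 9 → 11 → 13 → 16 → 21 → 23 → 24); step 8 is a one-step branch.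

**Step 7 (key step).** The zinc enolate may be consumed by routes other than C–C reductive elimination: intramolecular addition to C11 with loss of methoxide, or fragmentation to a ketene and the C22 alkoxide on warming. Transmetallation may also stall because the tether has to reach the s-cis ester geometry, so that the triflate is reduced or hydrolysed instead, and C29 may emerge mainly as the epimer. Fallback: the C24–C29 bond is made intermolecularly and ring D is closed by lactonisation. Setting out from 9, silylation (Et3SiCl, imidazole) gives the triethylsilyl ether F1, and triflation as in step 6 gives the enol triflate F2. A Negishi-type coupling of F2 with the Reformatsky reagent (1-tert-butoxy-1-oxopropan-2-yl)zinc bromide F4, made from tert-butyl 2-bromopropanoate F3 and zinc dust, under Pd2(dba)3 and P(t-Bu)3 gives the tert-butyl ester F5; both C29 epimers are expected, and the substrate never meets a strong base. CF3CO2H in CH2Cl2 then removes the tert-butyl and triethylsilyl groups, and the δ-hydroxy acid lactonises, which brings the route back at 16.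

**Step 4.** Enantioselection in the methyl transfer may be insufficient, since five-membered enones with Me2Zn are the least favourable case for this catalyst class; the aldol may also be incompletely anti-selective, and the enolate may attack C11 of 5. Fallback: the same regiodefined enolate is generated by asymmetric conjugate reduction. Setting out from 5, the partner is made from 3-methylcyclopent-2-en-1-one F6, which is reduced with Ph2SiH2 under CuCl, NaOt-Bu and p-tol-BINAP (the ligand enantiomer that gives 3S) to bis{[(3S)-3-methylcyclopent-1-en-1-yl]oxy}diphenylsilane F7. A Mukaiyama aldol reaction of F7 with 5 (BF3·OEt2, CH2Cl2, −78 °C) brings the route back at 9.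

**Step 6.** Proton exchange may generate the C23 enolate, which would expel propanoate to give an enone, or the enolate oxygen may accept the propanoyl group. Fallback: the alcohol is carried through the triflation as a silyl ether, a much poorer leaving group. Setting out from 9, t-BuMe2SiOTf and 2,6-lutidine give the silyl ether F8, KN(SiMe3)2 and PhNTf2 give the enol triflate F9, HF·pyridine gives the hydroxy enol triflate F10, and acylation as in step 5 brings the route back at 13.

**Step 9.** The basic, hindered dithiane anion may abstract the allylic, lactone-activated proton on C29 and not add to C14 (lactone recovered, C29 scrambled), or it may add to C8 or C11 of the coumarin. Fallback: acylation of a sulfone-stabilised carbanion followed by oxidative desulfonylation. Setting out from 16, the lithio derivative of [(3-methylbutyl)sulfonyl]benzene F11 (n-BuLi, THF, −78 °C) opens the lactone to the β-keto sulfone F12, which is deprotonated as it forms and so protected from further addition. Its dianion (LiN(SiMe3)2) is oxidised with MoO5·pyridine·HMPA, loss of sulfinate gives 22, and 22 closes to 23, where the route is rejoined.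

**Step 11.** The exchange at C11 may be slow, so that acid instead shifts C24=C25 into conjugation through the enol of 22, ionises C22–O21, or lets the (29S) lactol close before the C29 epimers have equilibrated. Fallback: the methyl ether is removed first under non-acidic conditions and the ring is then closed by dehydration. Setting out from 23, LiI in EtOAc at 70 °C cleaves the methyl group by SN2 attack to give the 4-hydroxycoumarin lactol F13. Pyridinium p-toluenesulfonate in benzene with azeotropic removal of water closes ring C by vinylogous esterification and brings the route back at 24.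

## Further compounds

F1 | step 7 | (2S,3S)-2-[(R)-(4-methoxy-5-methyl-2-oxo-2H-chromen-3-yl)(triethylsilyloxy)methyl]-3-methylcyclopentan-1-one | Cc1cccc2oc(=O)c(c(OC)c12)[C@H](O[Si](CC)(CC)CC)[C@H]1C(=O)CC[C@@H]1C
F2 | step 7 | (1S,5S)-1-[(R)-(4-methoxy-5-methyl-2-oxo-2H-chromen-3-yl)(triethylsilyloxy)methyl]-5-methylcyclopent-2-en-2-yl trifluoromethanesulfonate | Cc1cccc2oc(=O)c(c(OC)c12)[C@H](O[Si](CC)(CC)CC)[C@H]1C(OS(=O)(=O)C(F)(F)F)=CC[C@@H]1C
F3 | step 7 | tert-butyl 2-bromopropanoate (purchased, racemic) | CC(Br)C(=O)OC(C)(C)C
F4 | step 7 | (1-tert-butoxy-1-oxopropan-2-yl)zinc bromide | CC([Zn]Br)C(=O)OC(C)(C)C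
F5 | step 7 | tert-butyl (2R)-2-{(4S,5R)-5-[(R)-(4-methoxy-5-methyl-2-oxo-2H-chromen-3-yl)(triethylsilyloxy)methyl]-4-methylcyclopent-1-en-1-yl}propanoate (drawn as the 2R epimer) | Cc1cccc2oc(=O)c(c(OC)c12)[C@H](O[Si](CC)(CC)CC)[C@H]1C(=CC[C@@H]1C)[C@@H](C)C(=O)OC(C)(C)C
F6 | step 4 | 3-methylcyclopent-2-en-1-one (purchased) | CC1=CC(=O)CC1
F7 | step 4 | bis{[(3S)-3-methylcyclopent-1-en-1-yl]oxy}diphenylsilane | C[C@H]1CCC(O[Si](OC2=C[C@@H](C)CC2)(c3ccccc3)c4ccccc4)=C1
F8 | step 6 | (2S,3S)-2-[(R)-(tert-butyldimethylsilyloxy)(4-methoxy-5-methyl-2-oxo-2H-chromen-3-yl)methyl]-3-methylcyclopentan-1-one | Cc1cccc2oc(=O)c(c(OC)c12)[C@H](O[Si](C)(C)C(C)(C)C)[C@H]1C(=O)CC[C@@H]1C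
F9 | step 6 | (1S,5S)-1-[(R)-(tert-butyldimethylsilyloxy)(4-methoxy-5-methyl-2-oxo-2H-chromen-3-yl)methyl]-5-methylcyclopent-2-en-2-yl trifluoromethanesulfonate | Cc1cccc2oc(=O)c(c(OC)c12)[C@H](O[Si](C)(C)C(C)(C)C)[C@H]1C(OS(=O)(=O)C(F)(F)F)=CC[C@@H]1C
F10 | step 6 | (1S,5S)-1-[(R)-hydroxy(4-methoxy-5-methyl-2-oxo-2H-chromen-3-yl)methyl]-5-methylcyclopent-2-en-2-yl trifluoromethanesulfonate | Cc1cccc2oc(=O)c(c(OC)c12)[C@H](O)[C@H]1C(OS(=O)(=O)C(F)(F)F)=CC[C@@H]1C
F11 | step 9 | [(3-methylbutyl)sulfonyl]benzene | CC(C)CCS(=O)(=O)c1ccccc1
F12 | step 9 | (2R)-2-{(4S,5R)-5-[(R)-hydroxy(4-methoxy-5-methyl-2-oxo-2H-chromen-3-yl)methyl]-4-methylcyclopent-1-en-1-yl}-6-methyl-4-(phenylsulfonyl)heptan-3-one (both epimers at the sulfonyl-bearing carbon) | Cc1cccc2oc(=O)c(c(OC)c12)[C@H](O)[C@H]3C(=CC[C@@H]3C)[C@@H](C)C(=O)C(CC(C)C)S(=O)(=O)c4ccccc4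
F13 | step 11 | 1-[(1R,3R,4R,7S,7aR)-3-hydroxy-1-(4-hydroxy-5-methyl-2-oxo-2H-chromen-3-yl)-4,7-dimethyl-1,3,4,6,7,7a-hexahydrocyclopenta[c]pyran-3-yl]-3-methylbutan-1-one | O[C@@]1(C(=O)CC(C)C)O[C@@H](c3c(O)c4c(C)cccc4oc3=O)[C@H]2C(=CC[C@@H]2C)[C@H]1C
A1 | alternative 1 | 3-[(2E)-but-2-enoyl]-4-methoxy-5-methyl-2H-chromen-2-one | C/C=C/C(=O)c1c(OC)c2c(C)cccc2oc1=O
A2 | alternative 1 | ethyl (2S)-2-methyl-3-(trimethylsilyl)penta-3,4-dienoate | CCOC(=O)[C@H](C)C(=C=C)[Si](C)(C)C
A3 | alternative 1 | ethyl (2R)-2-[(4S,5R)-5-(4-methoxy-5-methyl-2-oxo-2H-chromene-3-carbonyl)-4-methyl-2-(trimethylsilyl)cyclopent-1-en-1-yl]propanoate | Cc1cccc2oc(=O)c(c(OC)c12)C(=O)[C@H]3C(=C([Si](C)(C)C)C[C@@H]3C)[C@@H](C)C(=O)OCC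
A4 | alternative 2 | (2S,3S)-2-[(R)-hydroxy(4-methoxy-5-methyl-2-oxo-2H-chromen-3-yl)methyl]-3-methylcyclopentan-1-one (identical with 9) | Cc1cccc2oc(=O)c(c(OC)c12)[C@H](O)[C@H]1C(=O)CC[C@@H]1C
A5 | alternative 3 | methyl {3-methoxy-4,7-dimethyl-3-[2-(2-methylpropyl)-1,3-dithian-2-yl]-1,3,4,6,7,7a-hexahydrocyclopenta[c]pyran-1-yl}acetate, configured as in the target | CO[C@@]1(C4(CC(C)C)SCCCS4)O[C@@H](CC(=O)OC)[C@H]2C(=CC[C@@H]2C)[C@H]1C
A6 | alternative 3 | 2,2,5-trimethyl-4H-1,3-benzodioxin-4-one | CC1(C)OC(=O)c2c(C)cccc2O1
A7 | alternative 3 | bridged ketal of the target skeleton with C15 masked as a 1,3-dithiane | Cc1cccc2oc(=O)c3c(c12)O[C@@]1(C4(CC(C)C)SCCCS4)O[C@@H]3[C@H]2C(=CC[C@@H]2C)[C@H]1C
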